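(The readings stem from a simulated flask from invented constants, and the scatter is random.)

The partner is the species to price in this flask, since the summer and dawn runs level off at different heights of target with different partner charges.

| flask | starting material | partner | second substrate | remark | time |
|---|---|---|---|---|---|
| summer | 0.40 M | 1.7 equiv (in portions, 3) | 1 equiv | run made earlier; portions every 3.0 min |  |
| dawn | 0.40 M | 2.6 equiv (in portions, 3) | 1 equiv | run made earlier; portions every 3.0 min |  |
| flask | 0.40 M | 1.20 equiv (in portions, 3) | 1.00 equiv | the portions of partner follow each other after 3.0 min, the first at the start | 50 min |

| run | time / min | starting material / % | target / % |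
|---|---|---|---|
| summer | 3.00 | 82 | 16 |
| summer | 6.00 | 59 | 37 |
| summer | 12.0 | 31 | 66 |
| summer | 20.0 | 26 | 73 |
| summer | 40.0 | 28 | 74 |
| dawn | 3.00 | 70 | 26 |
| dawn | 6.00 | 51 | 58 |
| dawn | 12.0 | 14 | 83 |
| dawn | 20.0 | 6 | 92 |
| dawn | 40.0 | 5 | 97 |

(each reading ± 2 percentage points)

- why nothing more happens at 50 min, or that something still does (forward and back rates have come level / the partner has run out first / all of the starting material has reacted / it is still moving)
- share of the starting material used up at 50 min
- target at 50 min, in percent of the starting material charged

- the numbers in the tables scatter by 2 percentage points (one standard deviation)
- the reaction counts as stopped when no species that holds the starting material changes by six tenths of a point or more over the second half of the time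

The summer run lies flat from 20.0 min to 40.0 min, with target at 74% and starting material still present, and it reads 2.30 as its partner price, the equivalents of partner charged per equivalent of target at the plateau. The bracket assumes that each further equivalent of partner buys no more target than the one before. A smaller charge then pays no more than the summer price, so 1.20 equiv gives a lower bound of 52.2%. The step from summer to dawn cost 3.91 per equivalent of target, dearer than the average, and walking down from summer at that price gives an upper bound of 61.2%. This reckoning commits to the middle of that bracket, 56.7%.

The forecast differs slightly, lying inside the bracket but below that middle: 54% used up (46% to 63%), target 54% (45% to 62%), and as the ending, the partner has run out first. It adds that “the number is firmer than the cause”.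

At 50 min the flask has used up 57.1% of its starting material and holds 57.1% target, and the ending is that the partner has run out first.

    starting material + partner → target (k = 0.00800 M⁻¹ s⁻¹)
    second substrate + partner → second product (k = 0.00430 M⁻¹ s⁻¹)
    second substrate → decomposition product (k = 1.40 × 10⁻⁵ s⁻¹)
    partner → decomposed reagent (k = 0.00100 s⁻¹)

The partner, the limiting reagent here, stands at 0% of its charge at 50.0 min, against 42.9% for starting material. At 6.00 min the flask's rate of partner loss is 2.07 times its rate into target, and at 25.0 min that ratio is higher, 2.50. The flask's whole run pays 2.10, less than the summer reading 2.30. For the neighbour charged with 0.480 equiv of partner, the summer price gives a floor of 20.9%, and its target stands at 24.9%.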